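**Plan**

- Retrosynthesis: the acetate is cut back to an acetyl group on C6 (Baeyer–Villiger, C6–O). The side chain is cut at C12–C13 (B-alkyl Suzuki–Miyaura), at C11–C12 (ylide homologation of a 9α,11-epoxide) and at C9–C11 (methylenation of a C9 ketone). The decalin is cut at C5–C10 and C6–C7.
- Enabling feature: in ring B, C9–O and C6–O are 1,4-related, with the quaternary C10 next to C9 and the ring-fusion C5 next to C6. C7=C8–C9(OSi)=C10 is therefore a 2-silyloxydiene and C5=C6–C(O)CH3 an (E)-enone (acetyl = masked acetate), tethered through C1–C4 of ring A.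
- Forward: a linear chain is assembled from isobutyronitrile (C4, C18, C19, C5), 1,3-diiodopropane (C1–C3), N-methoxy-N-methylpropanamide (C9, C10, C20), isopropenylmagnesium bromide (C7, C8, C17) and a ketophosphonate (C6, acetyl). One catalytic event then closes ring A (C5–C10) and ring B (C6–C7). The butenolide is added last.
- Stereochemistry: C5 is set by a chiral boron Lewis acid; C10 and C6 are relayed from it in the same event. C8 is set by equilibration next to the C9 ketone, and C9 by α-face epoxidation anti to the C10 methyl.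

Key step: step 7

**Remarks**

- Labdane numbering is used (decalin C1–C10, side chain C11–C16, C17 on C8, C18/C19 on C4, C20 on C10); α/β refer to the usual orientation with the C10 methyl β.
- The target SMILES is read as (5S,6S,8R,9R,10S): trans-decalin with 5α-H, 6α-OAc (equatorial), 8α-CH3 (equatorial), 9α-OH (axial) and the side chain 9β.
- Assumption: the (S)-configured oxazaborolidinium ion is taken to expose the Si face of C5 of the bound enone (α-C–H···O binding model); if the sense were opposite, the mirror-image catalyst would be used with no other change.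
- The silyl dienol ether (8, 9, 11) is carried as a mixture of geometric isomers at the tetrasubstituted enol ether.
- A side-chain organometallic is not added directly to the C9 ketone, because attack anti to the axial C10 methyl would place the chain α; the oxygen is instead the group delivered to the α face (step 10).

**Route**

Step 1
Reactants: 1 isobutyronitrile; 2 1,3-diiodopropane
Product: 3 5-iodo-2,2-dimethylpentanenitrile
Conditions: LiN(iPr)2, THF, −78 °C; then 2 (3 equiv), −78 °C → rt
Reagents that add atoms: none
Why: SN2 alkylation of the lithiated nitrile with excess primary diiodide installs the quaternary C4 with both methyl groups; no stereocenter is formed.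

Step 2
Reactants: 4 N-methoxy-N-methylpropanamide; 3 5-iodo-2,2-dimethylpentanenitrile
Product: 5 6-cyano-N-methoxy-N,2,6-trimethylheptanamide (racemic)
Conditions: LiN(iPr)2, THF, −78 °C; then 3, DMPU, −78 → −20 °C
Reagents that add atoms: none
Why: Amide enolate alkylation (SN2) with the primary iodide forms the C1–C10 bond, the hindered tertiary nitrile being inert to the enolate; the new center C10 is racemic and is erased in step 4.

Step 3
Reactants: 5 6-cyano-N-methoxy-N,2,6-trimethylheptanamide; 6 isopropenylmagnesium bromide (CH2=C(CH3)MgBr)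
Product: 7 2,2,6,8-tetramethyl-7-oxonon-8-enenitrile (racemic)
Conditions: THF, −20 → 0 °C; cold 1 M HCl
Reagents that add atoms: none
Why: Grignard acylation of an N-methoxy-N-methylamide stops at the ketone because of the stable magnesium chelate, and the tertiary nitrile does not react at or below 0 °C.

Step 4
Reactants: 7 2,2,6,8-tetramethyl-7-oxonon-8-enenitrile
Product: 8 2,2,6,8-tetramethyl-7-(triisopropylsilyloxy)nona-6,8-dienenitrile (6E/6Z mixture)
Conditions: KN(SiMe3)2, THF, −78 °C; then iPr3SiOTf, −78 → 0 °C
Reagents that add atoms: triisopropylsilyl trifluoromethanesulfonate, CC(C)[Si](C(C)C)(C(C)C)OS(=O)(=O)C(F)(F)F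
Why: Kinetic enolisation at the only enolisable position (C10–H) and O-silylation give the cross-conjugated 2-silyloxydiene; the geometry of the tetrasubstituted enol ether is not controlled and is not needed in step 7.

Step 5
Reactants: 8 2,2,6,8-tetramethyl-7-(triisopropylsilyloxy)nona-6,8-dienenitrile
Product: 9 2,2,6,8-tetramethyl-7-(triisopropylsilyloxy)nona-6,8-dienal (6E/6Z mixture)
Conditions: iBu2AlH, toluene, −78 °C; then aq. potassium sodium tartrate, rt
Reagents that add atoms: water, O
Why: Partial reduction of the nitrile to the aluminium aldimine and hydrolysis on work-up is the standard nitrile-to-aldehyde reduction, the aldehyde being non-enolisable and the silyl enol ether inert to the hydride.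

Step 6
Reactants: 9 2,2,6,8-tetramethyl-7-(triisopropylsilyloxy)nona-6,8-dienal; 10 dimethyl (2-oxopropyl)phosphonate
Product: 11 (3E)-5,5,9,11-tetramethyl-10-(triisopropylsilyloxy)dodeca-3,9,11-trien-2-one (9E/9Z mixture)
Conditions: Ba(OH)2, THF/H2O (40:1), rt
Reagents that add atoms: none
Why: Horner–Wadsworth–Emmons olefination with a β-ketophosphonate under mild Ba(OH)2 conditions should give the (E)-enone, and the basic medium leaves the silyl enol ether intact.

Step 7
Reactants: 11 (3E)-5,5,9,11-tetramethyl-10-(triisopropylsilyloxy)dodeca-3,9,11-trien-2-one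
Product: 13 trans-fused silyl enol ether 6α-acetyl-4,4,8,10β-tetramethyl-9-(triisopropylsilyloxy)-5α-octal-8-ene, via Michael zwitterion 12 (not isolated)
Conditions: (S)-3,3-diphenyl-1-(o-tolyl)tetrahydro-1H,3H-pyrrolo[1,2-c][1,3,2]oxazaborole (20 mol %), HNTf2 (16 mol %), CH2Cl2, −78 → −40 °C; Et3N quench
Reagents that add atoms: none
Why: Proposed new method: the boron Lewis acid binds the enone carbonyl of 11 and C10 of the silyl dienol ether adds to the activated C5 in a Mukaiyama–Michael step (6-exo-trig closure of ring A, the C5–C10 bond), giving zwitterion 12 whose C6 enolate collapses onto C7 of the silyloxyallyl cation (6-endo-trig Michael closure of ring B), a stepwise formal [4+2] cycloaddition. The closest known reaction types are the oxazaborolidinium-catalysed Diels–Alder reaction of 2-silyloxydienes with enones and the Lewis-acid-promoted intramolecular double Michael reaction of enone-tethered dienolates; new is the fully substituted enol ether terminus that becomes the quaternary C10 under catalyst control. C5 is set by the catalyst, which shields the Re face of the s-trans enone so that C10 adds to the Si face of C5. C10 follows from C5 through the chair-like transition state of ring A in which the enone arm and the silyloxyallyl arm are both equatorial and the C10 methyl is axial (trans ring fusion, the endo mode of the (E)-enone), and C6 follows from the chair closure of ring B with the acetyl group equatorial, which is also the thermodynamic position. The step needs enantioface selectivity at C5, trans over cis fusion and C–C bond formation before loss of the silyl group: the catalyst, the all-equatorial chair favoured by the C4 gem-dimethyl group (which also speeds ring closure) and the bulky triisopropylsilyl group, which disfavours silyl transfer and racemic silyl-cation catalysis, are meant to secure them. Because the two bonds form in separate steps, both geometric isomers of the enol ether should converge on 13.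

Step 8
Reactants: 13 trans-fused silyl enol ether
Product: 15 6α-(2-methyl-1,3-dioxolan-2-yl)-4,4,8α,10β-tetramethyl-5α-decalin-9-one, via diketone 14 (not isolated)
Conditions: TsOH·H2O (cat.), wet THF, rt; then ethylene glycol, benzene, reflux with azeotropic removal of water
Reagents that add atoms: ethylene glycol, OCCO
Why: Acid hydrolysis of the silyl enol ether gives the C9 ketone, whose C8 methyl equilibrates by enolisation to the equatorial 8α position (the 8β epimer is 1,3-diaxial to the C10 methyl), and acetal formation is chemoselective for the unhindered methyl ketone over the C9 ketone flanked by a quaternary and a tertiary carbon.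

Step 9
Reactants: 15 keto acetal
Product: 16 6α-(2-methyl-1,3-dioxolan-2-yl)-4,4,8α,10β-tetramethyl-9-methylene-5α-decalin
Conditions: Ph3PCH3Br, KOtBu, toluene, 100 °C
Reagents that add atoms: methyltriphenylphosphonium bromide, C[P+](c1ccccc1)(c1ccccc1)c1ccccc1.[Br-]
Why: Wittig methylenation with the ylide generated by KOtBu in hot toluene is the established answer to hindered ketones, and the acetal keeps the acetyl group away from the ylide and from enolate chemistry.

Step 10
Reactants: 16 exocyclic alkene
Product: 17 9α,11-epoxide (spiro-oxirane at C9 with the oxygen α)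
Conditions: mCPBA, NaHCO3, CH2Cl2, 0 °C
Reagents that add atoms: meta-chloroperoxybenzoic acid, OOC(=O)c1cccc(Cl)c1
Why: Prilezhaev epoxidation of the 1,1-disubstituted alkene should occur from the α face (axial approach) because the β face is screened by the adjacent axial C10 methyl, which sets C9 with the oxygen α.

Step 11
Reactants: 17 9α,11-epoxide
Product: 18 9α-hydroxy-9β-vinyl compound (tertiary allylic alcohol)
Conditions: Me3SI (4 equiv), nBuLi, THF, −10 °C → rt
Reagents that add atoms: trimethylsulfonium iodide, C[S+](C)C.[I-]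
Why: In this epoxide-to-allylic-alcohol homologation, dimethylsulfonium methylide opens the epoxide at the CH2 terminus and a second ylide equivalent triggers α′,β-elimination of dimethyl sulfide, so the C9–O bond is untouched and the 9α-hydroxy configuration is retained.

Step 12
Reactants: 18 9α-hydroxy-9β-vinyl compound; 19 3-bromofuran-2(5H)-one
Product: 21 acetal-protected butenolide 9α-hydroxy-9β-[2-(2-oxo-2,5-dihydrofuran-3-yl)ethyl] compound, via B-alkyl-9-BBN borane 20 (not isolated)
Conditions: 9-borabicyclo[3.3.1]nonane (9-BBN-H), THF, 0 °C → rt; then 19, PdCl2(dppf) (5 mol %), AsPh3, Cs2CO3, DMF/H2O, rt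
Reagents that add atoms: none
Why: Anti-Markovnikov hydroboration of the vinyl group and B-alkyl Suzuki–Miyaura coupling of the primary alkylborane with the α-bromo-α,β-unsaturated lactone form the C12–C13 bond without touching a stereocenter.

Step 13
Reactants: 21 acetal-protected butenolide
Product: 22 6α-acetyl-9α-hydroxy-labd-13-en-16,15-olide skeleton lacking the acetate oxygen (methyl ketone)
Conditions: 1 M HCl, THF, rt
Reagents that add atoms: water, O
Why: Mild aqueous acid hydrolyses the dioxolane to the methyl ketone while the tertiary alcohol and the butenolide are stable under these conditions.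

Step 14
Reactants: 22 methyl ketone
Product: 23 (5S,6S,8R,9R,10S)-6-acetoxy-9-hydroxylabd-13-en-16,15-olide (target)
Conditions: mCPBA, NaHCO3, CH2Cl2, rt
Reagents that add atoms: meta-chloroperoxybenzoic acid, OOC(=O)c1cccc(Cl)c1
Why: Baeyer–Villiger oxidation of the methyl ketone, with migration of the secondary C6 in preference to methyl and with retention, should give the 6α-acetate, the electron-poor butenolide alkene being inert to the peracid.

**Compound list**

1 | isobutyronitrile | CC(C)C#N | starting material
2 | 1,3-diiodopropane | ICCCI | starting material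
3 | 5-iodo-2,2-dimethylpentanenitrile | N#CC(C)(C)CCCI | intermediate
4 | N-methoxy-N-methylpropanamide | CCC(=O)N(C)OC | starting material
5 | 6-cyano-N-methoxy-N,2,6-trimethylheptanamide (racemic) | CON(C)C(=O)C(C)CCCC(C)(C)C#N | intermediate
6 | isopropenylmagnesium bromide | C=C(C)[Mg]Br | starting material
7 | 2,2,6,8-tetramethyl-7-oxonon-8-enenitrile (racemic) | C=C(C)C(=O)C(C)CCCC(C)(C)C#N | intermediate
8 | 2,2,6,8-tetramethyl-7-(triisopropylsilyloxy)nona-6,8-dienenitrile (6E/6Z mixture) | C=C(C)C(O[Si](C(C)C)(C(C)C)C(C)C)=C(C)CCCC(C)(C)C#N | intermediate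
9 | 2,2,6,8-tetramethyl-7-(triisopropylsilyloxy)nona-6,8-dienal (6E/6Z mixture) | C=C(C)C(O[Si](C(C)C)(C(C)C)C(C)C)=C(C)CCCC(C)(C)C=O | intermediate
10 | dimethyl (2-oxopropyl)phosphonate | CC(=O)CP(=O)(OC)OC | starting material
11 | (3E)-5,5,9,11-tetramethyl-10-(triisopropylsilyloxy)dodeca-3,9,11-trien-2-one (9E/9Z mixture) | C=C(C)C(O[Si](C(C)C)(C(C)C)C(C)C)=C(C)CCCC(C)(C)/C=C/C(C)=O | intermediate
12 | Michael zwitterion: ring A closed (5α-H, 10β-CH3), C9 silyloxyallyl cation, C6 enolate; drawn without the bound catalyst | C=C(C)C(=[O+][Si](C(C)C)(C(C)C)C(C)C)[C@@]1(C)CCCC(C)(C)[C@@H]1C=C(C)[O-] | intermediate (not isolated)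
13 | 1-[(1S,4aS,8aS)-3,4a,8,8-tetramethyl-4-(triisopropylsilyloxy)-1,2,4a,5,6,7,8,8a-octahydronaphthalen-1-yl]ethanone (labdane numbering: 6α-acetyl, 5α-H, 10β-CH3, C8=C9 silyl enol ether) | CC(=O)[C@H]1CC(C)=C(O[Si](C(C)C)(C(C)C)C(C)C)[C@@]2(C)CCCC(C)(C)[C@H]12 | intermediate
14 | 6α-acetyl-4,4,8α,10β-tetramethyl-5α-decalin-9-one (diketone) | CC(=O)[C@H]1C[C@@H](C)C(=O)[C@@]2(C)CCCC(C)(C)[C@H]12 | intermediate (not isolated)
15 | 6α-(2-methyl-1,3-dioxolan-2-yl)-4,4,8α,10β-tetramethyl-5α-decalin-9-one | CC1(OCCO1)[C@H]2C[C@@H](C)C(=O)[C@@]3(C)CCCC(C)(C)[C@H]23 | intermediate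
16 | 6α-(2-methyl-1,3-dioxolan-2-yl)-4,4,8α,10β-tetramethyl-9-methylene-5α-decalin | CC1(OCCO1)[C@H]2C[C@@H](C)C(=C)[C@@]3(C)CCCC(C)(C)[C@H]23 | intermediate
17 | 9α,11-epoxide of 16 (spiro-oxirane, oxygen α, CH2 β) | CC1(OCCO1)[C@H]2C[C@@H](C)[C@]4(CO4)[C@@]3(C)CCCC(C)(C)[C@H]23 | intermediate
18 | 9α-hydroxy-9β-vinyl-6α-(2-methyl-1,3-dioxolan-2-yl)-4,4,8α,10β-tetramethyl-5α-decalin | CC1(OCCO1)[C@H]2C[C@@H](C)[C@](O)(C=C)[C@@]3(C)CCCC(C)(C)[C@H]23 | intermediate
19 | 3-bromofuran-2(5H)-one | O=C1OCC=C1Br | starting material
20 | 9β-[2-(9-borabicyclo[3.3.1]nonan-9-yl)ethyl] analogue of 18 (hindered tertiary hydroxyl left free) | CC1(OCCO1)[C@H]2C[C@@H](C)[C@](O)(CCB4C5CCCC4CCC5)[C@@]3(C)CCCC(C)(C)[C@H]23 | intermediate (not isolated)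
21 | 9α-hydroxy-9β-[2-(2-oxo-2,5-dihydrofuran-3-yl)ethyl]-6α-(2-methyl-1,3-dioxolan-2-yl)-4,4,8α,10β-tetramethyl-5α-decalin | CC1(OCCO1)[C@H]2C[C@@H](C)[C@](O)(CCC4=CCOC4=O)[C@@]3(C)CCCC(C)(C)[C@H]23 | intermediate
22 | 6α-acetyl-9α-hydroxy-9β-[2-(2-oxo-2,5-dihydrofuran-3-yl)ethyl]-4,4,8α,10β-tetramethyl-5α-decalin | CC(=O)[C@H]1C[C@@H](C)[C@](O)(CCC2=CCOC2=O)[C@@]2(C)CCCC(C)(C)[C@H]12 | intermediate
23 | (5S,6S,8R,9R,10S)-6-acetoxy-9-hydroxylabd-13-en-16,15-olide | CC(=O)O[C@H]1C[C@@H](C)[C@](O)(CCC2=CCOC2=O)[C@@]2(C)CCCC(C)(C)[C@H]12 | target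

**Step count**

Total step count: 14. Longest linear sequence: 14 steps (from isobutyronitrile; all other building blocks are commercial).

**Steps most likely to fail**

Step 7 (proposed new method). The risk is loss of enantioface control through silyl transfer followed by achiral silyl-cation catalysis, or protodesilylation of the dienol ether before the C5–C10 bond forms. The fallback uses auxiliary control and known chemistry. Aldehyde 9 is condensed with diethyl {2-[(4S)-4-benzyl-2-oxo-1,3-oxazolidin-3-yl]-2-oxoethyl}phosphonate (LiCl, iPr2NEt, MeCN; Horner–Wadsworth–Emmons) to the N-enoyl oxazolidinone triene F1. Me2AlCl (CH2Cl2, −30 °C) then promotes the auxiliary-controlled intramolecular Diels–Alder reaction through the chelated s-cis imide, whose benzyl group blocks the Re face of C5, to give the imide cycloadduct F2. LiSEt (THF, 0 °C) removes the auxiliary to give the S-ethyl thioester F3, and Me2CuLi (Et2O, −78 °C) converts F3 into methyl ketone 13, where the route is rejoined.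

Step 11. The risk is slow attack of the ylide at the neopentyl-type CH2 of the spiro-epoxide, with lithium-salt-induced rearrangement of the epoxide to an aldehyde taking over. The fallback sets out from alkene 16 and makes the C11–C12 bond by olefination of a carbonyl group, not by substitution at a hindered carbon. Alkene 16 is dihydroxylated from the α face (OsO4 cat., N-methylmorpholine N-oxide, acetone/H2O) to the 9α,11-diol F4. The primary alcohol is oxidised (SO3·pyridine, DMSO, iPr2NEt; Parikh–Doering oxidation) to the α-hydroxy aldehyde F5, and Wittig methylenation of F5 (Ph3P=CH2, THF) gives vinyl carbinol 18.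

Step 12. The risk is base-induced decomposition of the bromobutenolide or protodeboronation of the alkylborane outrunning transmetalation to palladium. The fallback sets out from epoxide 17 and builds the butenolide by carbonylation. Epoxide 17 is opened with allenylmagnesium bromide (CH2=C=CHMgBr, Et2O, −78 → 0 °C) to the homopropargylic alcohol F6. The alkyne is hydroxymethylated (nBuLi 2 equiv, paraformaldehyde, THF) to the propargylic alcohol F7. trans-Hydroalumination with NaAlH2(OCH2CH2OCH3)2 followed by iodination (I2, −78 °C) gives the (Z)-3-iodoallylic alcohol F8. Carbonylative lactonisation (Pd(PPh3)4, CO 1 atm, K2CO3, THF) then closes the butenolide and returns to 21.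

Further compounds
F1 | step 7 | (4S)-4-benzyl-3-[(2E)-4,4,8,10-tetramethyl-9-(triisopropylsilyloxy)undeca-2,8,10-trienoyl]-1,3-oxazolidin-2-one | C=C(C)C(O[Si](C(C)C)(C(C)C)C(C)C)=C(C)CCCC(C)(C)/C=C/C(=O)N1C(=O)OC[C@@H]1Cc1ccccc1
F2 | step 7 | imide cycloadduct: 6α-[(4S)-4-benzyl-2-oxo-1,3-oxazolidine-3-carbonyl] analogue of 13 | O=C([C@H]1CC(C)=C(O[Si](C(C)C)(C(C)C)C(C)C)[C@@]2(C)CCCC(C)(C)[C@H]12)N1C(=O)OC[C@@H]1Cc1ccccc1
F3 | step 7 | S-ethyl thioester analogue of 13 (6α-C(O)SEt) | CCSC(=O)[C@H]1CC(C)=C(O[Si](C(C)C)(C(C)C)C(C)C)[C@@]2(C)CCCC(C)(C)[C@H]12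
F4 | step 11 | 9α-hydroxy-9β-(hydroxymethyl) compound (9α,11-diol from 16) | CC1(OCCO1)[C@H]2C[C@@H](C)[C@](O)(CO)[C@@]3(C)CCCC(C)(C)[C@H]23
F5 | step 11 | 9α-hydroxy-9β-formyl compound (α-hydroxy aldehyde) | CC1(OCCO1)[C@H]2C[C@@H](C)[C@](O)(C=O)[C@@]3(C)CCCC(C)(C)[C@H]23
F6 | step 12 | 9α-hydroxy-9β-(but-3-yn-1-yl) compound | CC1(OCCO1)[C@H]2C[C@@H](C)[C@](O)(CCC#C)[C@@]3(C)CCCC(C)(C)[C@H]23
F7 | step 12 | 9α-hydroxy-9β-(5-hydroxypent-3-yn-1-yl) compound | CC1(OCCO1)[C@H]2C[C@@H](C)[C@](O)(CCC#CCO)[C@@]3(C)CCCC(C)(C)[C@H]23
F8 | step 12 | 9α-hydroxy-9β-[(3Z)-5-hydroxy-3-iodopent-3-en-1-yl] compound | CC1(OCCO1)[C@H]2C[C@@H](C)[C@](O)(CC/C(I)=C/CO)[C@@]3(C)CCCC(C)(C)[C@H]23
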